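Assumptions: the structure is taken exactly as the SMILES, that is a trans-(1R,2S) dihydronaphthalene core with both side-chain carbinol centres R. A one-pot sequence without isolation counts as one step.

**Retrosynthetic overview**
- The target comes from acid hydrolysis of the two side-chain catechol ketals of the 1-aryl-7,8-dihydroxy-1,2-dihydronaphthalene diester.
- The six-membered carbocycle is formed last, by a 4→6 ring expansion of a μ-truxinate-type cyclobutane. One catechol is oxidised to the o-quinone, the aryl-C–aryl-C bond breaks heterolytically, and the ring recloses at the carbon ortho to the quinone-derived enol. This gives the 7,8-dihydroxy pattern.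
- The cyclobutane is formed first, from (E)-3,3′,4,4′-tetrahydroxystilbene and a C2-symmetric fumarate that carries both (R)-aryl-lactic acid arms as stereocontrollers.
- The fumarate comes from fumaryl chloride and two (R)-aryl-lactates (ArMgBr + methyl (R)-glycidate). The stilbene comes from two ArBr and ethylene.
- All four aryl groups come from catechol through one common bromide.

**Step 1**
Reactants: 1 catechol
Product: 2 2,2-dimethyl-1,3-benzodioxole
Conditions: Me2C(OMe)2, p-TsOH (cat.), toluene, reflux (Soxhlet, 4 Å MS)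
Reagents that add atoms: 2,2-dimethoxypropane, COC(C)(C)OC
Why: Acid-catalysed transketalisation, driven to the five-membered catechol ketal by removal of methanol.

**Step 2**
Reactants: 2 2,2-dimethyl-1,3-benzodioxole
Product: 3 5-bromo-2,2-dimethyl-1,3-benzodioxole
Conditions: NBS, MeCN, 0 °C → rt
Reagents that add atoms: N-bromosuccinimide, O=C1CCC(=O)N1Br
Why: Electrophilic aromatic bromination, which goes para to a ring oxygen (position 5) and stops at the monobromide.

**Step 3**
Reactants: 3 5-bromo-2,2-dimethyl-1,3-benzodioxole; 4 methyl (2R)-oxirane-2-carboxylate (methyl (R)-glycidate)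
Product: 6 methyl (2R)-3-(2,2-dimethyl-1,3-benzodioxol-5-yl)-2-hydroxypropanoate, via (2,2-dimethyl-1,3-benzodioxol-5-yl)magnesium bromide 5 (not isolated)
Conditions: Mg, THF, 40 °C; then CuI (10 mol %), 4, THF, −40 → −20 °C; H2O/NH4Cl
Reagents that add atoms: none
Why: Copper-catalysed Grignard opening of a terminal epoxide (SN2 at CH2). The C2 stereocentre of the glycidate is not touched, so the R carbinol centre is carried over.

**Step 4**
Reactants: 6 methyl (2R)-3-(2,2-dimethyl-1,3-benzodioxol-5-yl)-2-hydroxypropanoate (2 equiv); 7 fumaryl chloride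
Product: 8 bis[(2R)-3-(2,2-dimethyl-1,3-benzodioxol-5-yl)-1-methoxy-1-oxopropan-2-yl] (E)-but-2-enedioate
Conditions: pyridine, DMAP (cat.), CH2Cl2, −10 °C → rt
Reagents that add atoms: none
Why: Double O-acylation of a secondary alcohol with an acid chloride. No bond to a stereocentre is broken and the E-alkene is retained.

**Step 5**
Reactants: 8 bis(methyl ester) fumarate
Product: 9 (2R,2′R)-2,2′-[(E)-but-2-enedioylbis(oxy)]bis[3-(2,2-dimethyl-1,3-benzodioxol-5-yl)propanoic acid]
Conditions: Me3SnOH (6 equiv), 1,2-DCE, 70 °C; then 0.1 M HCl wash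
Reagents that add atoms: trimethyltin hydroxide, C[Sn](C)(C)O
Why: Trimethyltin hydroxide ester cleavage is neutral and non-epimerising. It takes the unhindered methyl esters and leaves the secondary, conjugated fumarate esters and the ketals.

**Step 6**
Reactants: 3 5-bromo-2,2-dimethyl-1,3-benzodioxole (2 equiv); 10 ethylene
Product: 13 (E)-3,3′,4,4′-tetrahydroxystilbene, via 2,2-dimethyl-5-vinyl-1,3-benzodioxole 11 (not isolated), via (E)-1,2-bis(2,2-dimethyl-1,3-benzodioxol-5-yl)ethene 12 (not isolated)
Conditions: Pd(OAc)2 (2 mol %), P(o-tol)3, Et3N, DMF, ethylene (0.5 equiv, sealed), 110 °C; then 3 M HCl, THF, 50 °C, N2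
Reagents that add atoms: none
Why: Two consecutive Mizoroki–Heck arylations of ethylene give the E-stilbene. Aqueous acid then hydrolyses the ketals, so only the stilbene catechols are free later on.

**Step 7**
Reactants: 9 fumarate diacid; 13 (E)-3,3′,4,4′-tetrahydroxystilbene
Product: 14 (1S,2S,3S,4S)-3,4-bis(3,4-dihydroxyphenyl)cyclobutane-1,2-dicarboxylic acid bis[(1R)-1-carboxy-2-(2,2-dimethyl-1,3-benzodioxol-5-yl)ethyl] ester (esters trans, aryls trans, each aryl cis to the neighbouring ester)
Conditions: hν (365 nm LED), MeCN, −20 °C, N2, 0.3 M; C18 chromatography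
Reagents that add atoms: none
Why: Stilbene–fumarate [2+2] photocycloaddition through the singlet exciplex is suprafacial on both E-alkenes and gives the μ-truxinate arrangement; the two homochiral (R)-lactate-type arms are expected (chiral-fumarate-type induction, sense not proven for this ester) to shield one fumarate face and favour the (S,S) ester carbons, and in any case the C2-symmetric (R,R) adduct is a diastereomer that is removed by chromatography.

**Step 8**
Reactants: 14 μ-truxinate-type cyclobutane
Product: 17 (1R,2S)-1-(3,4-dihydroxyphenyl)-7,8-dihydroxy-1,2-dihydronaphthalene-2,3-dicarboxylic acid bis[(1R)-1-carboxy-2-(2,2-dimethyl-1,3-benzodioxol-5-yl)ethyl] ester, via the mono-o-quinone of the cyclobutane 15 (not isolated), via the ring-opened 8–8′ bis(2-hydroxy-p-quinone methide) 16 (not isolated)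
Conditions: o-chloranil (1.0 equiv, slow addition), 4 Å MS, MeCN/CH2Cl2, −35 °C; then Sc(OTf)3 (10 mol %), −35 → 0 °C; aq ascorbic acid
Reagents that add atoms: none
Why: Proposed new method: an oxidatively triggered 4→6 ring expansion of a donor–acceptor cyclobutane, in which two-electron oxidation turns one catechol into the o-quinone 15 and so makes its ring carbon an acceptor while the other catechol-bearing carbon is a donor; the strained, cis-crowded aryl-C–aryl-C bond then breaks heterolytically (Sc3+ chelates the 1,2-dione) to the bis(quinone methide) 16 with both succinate stereocentres intact; the only carbon nucleophile in 16 is the enol carbon of a 2-hydroxy-quinone methide (ortho to the future C8–OH), which adds to the other methide carbon to form the C1–C8a bond and the six-membered ring with the 7,8- rather than the 6,7-dihydroxy pattern; it adds anti to the retained (S)-C2 ester, so C1 becomes R (trans), and two proton shifts (loss of C3–H) restore both arenes and leave C3=C4; the process is stepwise and ionic, not concerted, and the closest known reaction types are Lewis-acid opening of donor–acceptor cyclobutanes, the vinylcyclobutane→cyclohexene ring expansion, and the biomimetic cyclisation of 8–8′ bis(quinone methides) from oxidised caffeic esters.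

**Step 9**
Reactants: 17 ring-expanded bis-ketal
Product: 18 CNP0244800.2 (target)
Conditions: TFA/H2O (9:1), CH2Cl2, 0 °C → rt, N2
Reagents that add atoms: none
Why: Acid hydrolysis of the two remaining catechol ketals. The esters, the C3=C4 bond and all four stereocentres are inert under these short, cold conditions.

**Compound list**
1 | catechol | Oc1ccccc1O | starting material
2 | 2,2-dimethyl-1,3-benzodioxole | CC1(C)Oc2ccccc2O1 | intermediate
3 | 5-bromo-2,2-dimethyl-1,3-benzodioxole | CC1(C)Oc2ccc(Br)cc2O1 | intermediate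
4 | methyl (2R)-oxirane-2-carboxylate | COC(=O)[C@H]1CO1 | starting material
5 | (2,2-dimethyl-1,3-benzodioxol-5-yl)magnesium bromide | CC1(C)Oc2ccc([Mg]Br)cc2O1 | intermediate
6 | methyl (2R)-3-(2,2-dimethyl-1,3-benzodioxol-5-yl)-2-hydroxypropanoate | O[C@H](Cc1ccc2OC(C)(C)Oc2c1)C(=O)OC | intermediate
7 | fumaryl chloride | O=C(Cl)/C=C/C(=O)Cl | starting material
8 | fumarate of two units of 6 (bis-methyl ester) | O=C(/C=C/C(=O)O[C@H](Cc1ccc2OC(C)(C)Oc2c1)C(=O)OC)O[C@H](Cc1ccc2OC(C)(C)Oc2c1)C(=O)OC | intermediate
9 | fumarate diacid | O=C(/C=C/C(=O)O[C@H](Cc1ccc2OC(C)(C)Oc2c1)C(=O)O)O[C@H](Cc1ccc2OC(C)(C)Oc2c1)C(=O)O | intermediate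
10 | ethylene | C=C | starting material
11 | 2,2-dimethyl-5-vinyl-1,3-benzodioxole | C=Cc1ccc2OC(C)(C)Oc2c1 | intermediate
12 | (E)-1,2-bis(2,2-dimethyl-1,3-benzodioxol-5-yl)ethene | CC1(C)Oc2ccc(/C=C/c3ccc4OC(C)(C)Oc4c3)cc2O1 | intermediate
13 | (E)-3,3′,4,4′-tetrahydroxystilbene | Oc1ccc(/C=C/c2ccc(O)c(O)c2)cc1O | intermediate
14 | (1S,2S,3S,4S) μ-truxinate-type cyclobutane | Oc1ccc(cc1O)[C@@H]1[C@H](C(=O)O[C@H](Cc2ccc3OC(C)(C)Oc3c2)C(=O)O)[C@@H](C(=O)O[C@H](Cc2ccc3OC(C)(C)Oc3c2)C(=O)O)[C@H]1c1ccc(O)c(O)c1 | intermediate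
15 | mono-o-quinone of 14 | Oc1ccc(cc1O)[C@@H]1[C@H](C(=O)O[C@H](Cc2ccc3OC(C)(C)Oc3c2)C(=O)O)[C@@H](C(=O)O[C@H](Cc2ccc3OC(C)(C)Oc3c2)C(=O)O)[C@H]1C1=CC(=O)C(=O)C=C1 | intermediate
16 | 8–8′ bis(2-hydroxy-p-quinone methide), succinate centres as in 14 | OC1=CC(=C[C@H](C(=O)O[C@H](Cc2ccc3OC(C)(C)Oc3c2)C(=O)O)[C@@H](C(=O)O[C@H](Cc2ccc3OC(C)(C)Oc3c2)C(=O)O)C=C2C=CC(=O)C(O)=C2)C=CC1=O | intermediate
17 | (1R,2S)-1-aryl-7,8-dihydroxy-1,2-dihydronaphthalene diester, side-chain catechols as acetonides | O=C(O[C@H](Cc1ccc2OC(C)(C)Oc2c1)C(=O)O)C1=Cc2ccc(O)c(O)c2[C@@H](c2ccc(O)c(O)c2)[C@@H]1C(=O)O[C@H](Cc1ccc2OC(C)(C)Oc2c1)C(=O)O | intermediate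
18 | CNP0244800.2 | O=C(O[C@H](Cc1ccc(O)c(O)c1)C(=O)O)C1=Cc2ccc(O)c(O)c2[C@@H](c2ccc(O)c(O)c2)[C@@H]1C(=O)O[C@H](Cc1ccc(O)c(O)c1)C(=O)O | target

**Totals**
- Total step count: 9.
- Longest linear sequence: 8 (steps 1 → 2 → 3 → 4 → 5 → 7 → 8 → 9).

**Three steps most likely to fail**

**Step 8 (the proposed new reaction).**
- Risks: 16 may fragment across the succinate bond, which amounts to a stepwise cycloreversion. Proton shift may come before ring closure, followed by para attack to give the 6,7-dihydroxy isomer. The o-quinone may tautomerise at the cyclobutane C–H. The product may be over-oxidised to the naphthalene.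
- Fallback, known chemistry only: it sets out from 6 and 3 and comes back at 18. Alcohol 6 is acylated with acryloyl chloride and pyridine to the acrylate ester F1. A Mizoroki–Heck reaction with 3 gives the fully protected methyl rosmarinate F2. Me3SnOH then gives the protected rosmarinic acid F3, and TFA/H2O gives (R)-rosmarinic acid F4. A one-electron 8–8′ oxidative phenol coupling with Mn(OAc)3 or FeCl3, as practised on caffeic esters, then gives a mixture of cyclolignans. Compound 18 is separated from its 6,7-regioisomer and its (1S,2R) diastereomer by preparative HPLC. Selectivity is poor, but every operation has precedent.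

**Step 7.**
- Risks: E/Z isomerisation and self-dimerisation of the stilbene, a short exciplex lifetime, and low or wrong-sense facial selectivity.
- Fallback: it changes both the ring disconnection (homodimerisation instead of cross-addition) and the activation mode (triplet energy transfer). It sets out from 6 and 3, passes through F1 and the Heck product F2 described above, and comes back at 18. Irradiation of F2 with an Ir(III) sensitiser under blue LED at high concentration gives the head-to-head, all-trans fully protected δ-truxinate F5. Its (S,S) ester-carbon diastereomer is separated from the (R,R) one on silica. Me3SnOH gives the δ-truxinate diacid F6, and TFA/H2O gives the octaphenol δ-truxinate F7. F7 is then submitted to the conditions of step 8. Fast quinone/catechol redox exchange should funnel the oxidation to the cyclobutane-bound catechol, the only one that reacts on irreversibly, and so give 18 directly.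

**Step 6.**
- Risks: control of the ethylene stoichiometry, and mixtures of styrene 11, 1,1-diarylethene and stilbene.
- Fallback: reductive carbonyl coupling instead of cross-coupling. It sets out from 3 and comes back at 12. Br/Li exchange with n-BuLi followed by DMF gives 2,2-dimethyl-1,3-benzodioxole-5-carbaldehyde F8. McMurry coupling (TiCl4, Zn, THF, reflux) then gives 12, which is hydrolysed as in the second half of step 6.

**Further compounds**
F1 | step 8 | acrylate ester of 6 | C=CC(=O)O[C@H](Cc1ccc2OC(C)(C)Oc2c1)C(=O)OC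
F2 | step 8 | fully protected methyl (R)-rosmarinate | CC1(C)Oc2ccc(/C=C/C(=O)O[C@H](Cc3ccc4OC(C)(C)Oc4c3)C(=O)OC)cc2O1
F3 | step 8 | protected (R)-rosmarinic acid | CC1(C)Oc2ccc(/C=C/C(=O)O[C@H](Cc3ccc4OC(C)(C)Oc4c3)C(=O)O)cc2O1
F4 | step 8 | (R)-rosmarinic acid | O=C(/C=C/c1ccc(O)c(O)c1)O[C@H](Cc1ccc(O)c(O)c1)C(=O)O
F5 | step 7 | fully protected (1S,2S,3R,4R) δ-truxinate | CC1(C)Oc2ccc(cc2O1)[C@H]1[C@H](C(=O)O[C@H](Cc2ccc3OC(C)(C)Oc3c2)C(=O)OC)[C@@H](C(=O)O[C@H](Cc2ccc3OC(C)(C)Oc3c2)C(=O)OC)[C@@H]1c1ccc2OC(C)(C)Oc2c1
F6 | step 7 | δ-truxinate diacid (four acetonides) | CC1(C)Oc2ccc(cc2O1)[C@H]1[C@H](C(=O)O[C@H](Cc2ccc3OC(C)(C)Oc3c2)C(=O)O)[C@@H](C(=O)O[C@H](Cc2ccc3OC(C)(C)Oc3c2)C(=O)O)[C@@H]1c1ccc2OC(C)(C)Oc2c1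
F7 | step 7 | octaphenol δ-truxinate | Oc1ccc(cc1O)[C@H]1[C@H](C(=O)O[C@H](Cc2ccc(O)c(O)c2)C(=O)O)[C@@H](C(=O)O[C@H](Cc2ccc(O)c(O)c2)C(=O)O)[C@@H]1c1ccc(O)c(O)c1
F8 | step 6 | 2,2-dimethyl-1,3-benzodioxole-5-carbaldehyde | CC1(C)Oc2ccc(C=O)cc2O1
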